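**Retrosynthetic overview**
1. The last step is global O-dealkylation of a fully ether-protected tetramer. No aryl–oxygen bond is made by coupling; both inner rings are built de novo.
2. The strategy rests on rings B and C. Each is a 1,2,3,5-tetraoxygenated benzene with its two bridging ether oxygens para (on C1 and C4), OH on C2 and C6, and H on C3 and C5. Each ring is cut into three two-carbon pieces: C1–C2 (an oxyketene from an oxyacetyl chloride), C3–C4 (an aryl ethynyl ether) and C5–C6 (ethoxyacetylene).
3. Ketene plus ethoxyacetylene gives a 4-oxy-3-ethoxycyclobutenone. Heating it with the aryl ethynyl ether (Danheiser-type benzannulation) closes the benzene ring with every oxygen already in place.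
4. Ring order: ring D is bought (as its aldehyde), ring C is grown onto the ring D oxygen, then ring B is grown between the ring C oxygen and the oxygen of bought ring A.

Key step: step 15

Remark: the target has no stereogenic element, so cyclobutenones 13 and 31 are used as racemates; dichloroacetylene 5 is toxic and explosive, is never isolated, and is generated from trichloroethylene in the flask each time it is needed (steps 3 and 9).

**Route**

Step 1
Reactants: 1 2,4,6-trimethoxybenzaldehyde
Product: 2 2,4,6-trimethoxyphenyl formate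
Conditions: mCPBA (1.3 equiv), CH2Cl2, 0 °C to rt
Reagents that add atoms: mCPBA (3-chloroperbenzoic acid), O=C(OO)c1cccc(Cl)c1
Why: Baeyer–Villiger oxidation, in which the very electron-rich aryl group migrates in preference to hydride, so the aldehyde should give the aryl formate.

Step 2
Reactants: 2 2,4,6-trimethoxyphenyl formate
Product: 3 2,4,6-trimethoxyphenol
Conditions: K2CO3 (cat.), MeOH, 0 °C, argon; dilute HCl work-up
Reagents that add atoms: none
Why: Base-catalysed methanolysis (transesterification) of a labile aryl formate, run under argon because the phenol oxidises easily.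

Step 3
Reactants: 3 2,4,6-trimethoxyphenol; 4 trichloroethylene
Product: 6 2-{[(E)-1,2-dichloroethenyl]oxy}-1,3,5-trimethoxybenzene, via dichloroacetylene 5 (not isolated)
Conditions: K2CO3 (2 equiv), 4 (3 equiv), DMF, 70 °C, argon
Reagents that add atoms: none
Why: Base removes HCl from trichloroethylene, and anti addition of the phenoxide and a proton across the resulting haloalkyne should give the (E)-1,2-dichlorovinyl ether (nucleophilic addition of a phenoxide to dichloroacetylene).

Step 4
Reactants: 6 2-{[(E)-1,2-dichloroethenyl]oxy}-1,3,5-trimethoxybenzene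
Product: 9 2-(ethynyloxy)-1,3,5-trimethoxybenzene, via chloroethynyl ether 7 (not isolated), via lithium acetylide 8 (not isolated)
Conditions: n-BuLi (2.2 equiv), THF, −78 to −40 °C; then H2O, −78 °C; use soon after preparation
Reagents that add atoms: none
Why: Greene-type ynol ether synthesis, in which vinyl deprotonation with loss of LiCl gives the chloroalkyne, chlorine–lithium exchange gives the acetylide and protonation gives the terminal ynol ether, while the low temperature holds back ortho-lithiation of ring D.

Step 5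
Reactants: 10 benzyloxyacetyl chloride; 11 ethoxyacetylene
Product: 13 rac-4-(benzyloxy)-3-ethoxycyclobut-2-en-1-one, via benzyloxyketene 12 (not isolated)
Conditions: 11 (3 equiv, hexane solution), Et3N (1.1 equiv, added over 4 h), CH2Cl2, 0 °C to rt
Reagents that add atoms: none
Why: Dehydrochlorination gives the ketene, and its [2+2] cycloaddition with the ynol ether joins the nucleophilic CH carbon of the alkyne to the ketene carbonyl carbon, so the 3-ethoxy-4-benzyloxy isomer should form; C4 is racemic and is erased later.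

Step 6
Reactants: 9 2-(ethynyloxy)-1,3,5-trimethoxybenzene; 13 rac-4-(benzyloxy)-3-ethoxycyclobut-2-en-1-one
Product: 18 2-(benzyloxy)-3-ethoxy-5-(2,4,6-trimethoxyphenoxy)phenol, via vinylketene 14 (not isolated), via vinylcyclobutenone 15 (not isolated), via dienylketene 16 (not isolated), via cyclohexadienone 17 (not isolated)
Conditions: 13 (1.5 equiv), degassed toluene, 80 to 110 °C, argon; then K2CO3, MeOH, rt (cleaves any aryl ester formed from product and ketene)
Reagents that add atoms: none
Why: Proposed new method: thermal four-electron opening of 13 (C4 benzyloxy group turning outward) should give vinylketene 14, whose carbonyl carbon is attacked by the nucleophilic CH carbon of ynol ether 9 in a [2+2] cycloaddition to give 15, and a second four-electron opening to dienylketene 16, six-electron electrocyclisation to 17 and enolisation then deliver ring C with the ring D oxygen para to the benzyloxy group; the closest known reaction type is the Danheiser benzannulation of cyclobutenones with alkoxyacetylenes, and the untested features are the 4-oxy-3-alkoxy pattern of the cyclobutenone and the aryl ethynyl ether partner.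

Step 7
Reactants: 18 2-(benzyloxy)-3-ethoxy-5-(2,4,6-trimethoxyphenoxy)phenol
Product: 19 2-(benzyloxy)-1-ethoxy-3-methoxy-5-(2,4,6-trimethoxyphenoxy)benzene
Conditions: MeI, K2CO3, DMF, rt
Reagents that add atoms: iodomethane, CI
Why: Williamson O-methylation of the only free phenol caps the C2 oxygen of ring C so that the C1 oxygen can be released selectively.

Step 8
Reactants: 19 2-(benzyloxy)-1-ethoxy-3-methoxy-5-(2,4,6-trimethoxyphenoxy)benzene
Product: 20 2-ethoxy-6-methoxy-4-(2,4,6-trimethoxyphenoxy)phenol
Conditions: H2 (1 atm), Pd/C (palladium on carbon), EtOAc/EtOH, rt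
Reagents that add atoms: none
Why: Hydrogenolysis cleaves only the benzyl ether; methyl, ethyl and diaryl ethers are inert under these conditions.

Step 9
Reactants: 20 2-ethoxy-6-methoxy-4-(2,4,6-trimethoxyphenoxy)phenol; 4 trichloroethylene
Product: 21 2-{[(E)-1,2-dichloroethenyl]oxy}-1-ethoxy-3-methoxy-5-(2,4,6-trimethoxyphenoxy)benzene
Conditions: K2CO3 (2 equiv), 4 (3 equiv), DMF, 70 to 80 °C, argon
Reagents that add atoms: none
Why: The phenoxide of 20 adds to dichloroacetylene 5, which base and trichloroethylene deliver again in the flask as in step 3, and anti protonation should give the (E)-1,2-dichlorovinyl ether; the electrophile is small and linear, so the two ortho alkoxy groups should not block the oxygen.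

Step 10
Reactants: 21 2-{[(E)-1,2-dichloroethenyl]oxy}-1-ethoxy-3-methoxy-5-(2,4,6-trimethoxyphenoxy)benzene
Product: 24 1-ethoxy-2-(ethynyloxy)-3-methoxy-5-(2,4,6-trimethoxyphenoxy)benzene, via chloroethynyl ether 22 (not isolated), via lithium acetylide 23 (not isolated)
Conditions: n-BuLi (2.2 equiv), THF, −78 to −50 °C; then H2O, −78 °C; use soon after preparation
Reagents that add atoms: none
Why: Same elimination, chlorine–lithium exchange and protonation sequence as in step 4, kept cold and close to stoichiometric so that the ring protons between two alkoxy groups are not lithiated.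

Step 11
Reactants: 25 3,5-dimethoxyphenol; 26 ethyl bromoacetate
Product: 27 ethyl (3,5-dimethoxyphenoxy)acetate
Conditions: K2CO3, acetone, reflux
Reagents that add atoms: none
Why: Williamson alkylation of an unhindered phenoxide with an activated primary bromide; this forms what will become the crowded ring A–O–C1 bond of ring B as a simple O–CH2 bond.

Step 12
Reactants: 27 ethyl (3,5-dimethoxyphenoxy)acetate
Product: 28 (3,5-dimethoxyphenoxy)acetic acid
Conditions: LiOH, THF/H2O, rt; then 1 M HCl
Reagents that add atoms: lithium hydroxide, [Li+].[OH-]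
Why: Ordinary ester saponification by acyl–oxygen cleavage.

Step 13
Reactants: 28 (3,5-dimethoxyphenoxy)acetic acid
Product: 29 (3,5-dimethoxyphenoxy)acetyl chloride
Conditions: (COCl)2 (1.5 equiv), CH2Cl2, 0 °C to rt, no DMF and no Lewis acid; evaporate and use crude at once
Reagents that add atoms: oxalyl chloride, O=C(Cl)C(=O)Cl
Why: Acid chloride formation; omitting DMF avoids Vilsmeier formylation of the electron-rich ring A, and the absence of Lewis acid and immediate use should limit Friedel–Crafts closure onto ring A.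

Step 14
Reactants: 29 (3,5-dimethoxyphenoxy)acetyl chloride; 11 ethoxyacetylene
Product: 31 rac-4-(3,5-dimethoxyphenoxy)-3-ethoxycyclobut-2-en-1-one, via aryloxyketene 30 (not isolated)
Conditions: 11 (3 equiv, hexane solution), Et3N (1.1 equiv, added over 4 h), CH2Cl2, 0 °C to rt
Reagents that add atoms: none
Why: Ketene–ynol ether [2+2] cycloaddition as in step 5; slow amine addition keeps the ketene dilute so that capture by excess ethoxyacetylene should outrun dimerisation, and the regiochemistry follows from alkyne CH attacking the ketene carbonyl carbon.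

Step 15
Reactants: 24 1-ethoxy-2-(ethynyloxy)-3-methoxy-5-(2,4,6-trimethoxyphenoxy)benzene; 31 rac-4-(3,5-dimethoxyphenoxy)-3-ethoxycyclobut-2-en-1-one
Product: 36 2-(3,5-dimethoxyphenoxy)-3-ethoxy-5-[2-ethoxy-6-methoxy-4-(2,4,6-trimethoxyphenoxy)phenoxy]phenol, via vinylketene 32 (not isolated), via vinylcyclobutenone 33 (not isolated), via dienylketene 34 (not isolated), via cyclohexadienone 35 (not isolated)
Conditions: 31 (1.5 equiv), degassed toluene, 80 to 110 °C, argon; then K2CO3, MeOH, rt
Reagents that add atoms: none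
Why: Proposed new method: heating should open 31 by four-electron electrocyclic cleavage of its C1–C4 bond, the C4 aryloxy donor turning outward, to give vinylketene 32; the CH terminus of ynol ether 24 then adds to the ketene carbonyl carbon in a [2+2] cycloaddition to give 33, which opens again, reversibly, to dienylketene 34, the isomer with the alkenyl group cis to the ketene carbon being the one consumed. Ring B closes by six-electron electrocyclisation of 34, which re-forms the bond between the former carbonyl carbon and the aryloxy-bearing carbon (C2–C1 of ring B), and enolisation of 35 gives the phenol; the C2–C3 and C4–C5 bonds of ring B come from the [2+2] step, so the ring and both of its diaryl ether links appear together. The closest known reaction type is the Danheiser benzannulation of cyclobutenones with alkoxy- and silyloxyacetylenes, supported by the thermal opening of 4-oxy-3-alkoxycyclobutenones in squarate (Moore) rearrangements; the untested features are the 4-aryloxy-3-ethoxy cyclobutenone and an aryl ethynyl ether as ketenophile. No stereocentre is set: C4 of 31 and the sp3 centres of 33 and 35 are racemic and vanish on aromatisation. Only regioselectivity is needed, and the polarisation of the ynol ether (nucleophilic CH carbon to electrophilic ketene carbon) secures it, placing the ring C oxygen para to the ring A oxygen, OH and OEt on either side of the ring A oxygen, and H at C3 and C5. The aryl ethynyl ether has no retro-ene pathway and is shielded by two ortho alkoxy groups, and the hindered ring A–O–C1 bond is already present as the sp3 ether of 31.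

Step 16
Reactants: 36 2-(3,5-dimethoxyphenoxy)-3-ethoxy-5-[2-ethoxy-6-methoxy-4-(2,4,6-trimethoxyphenoxy)phenoxy]phenol
Product: 37 tetraphlorethol C
Conditions: BBr3 (20 equiv), CH2Cl2, −78 °C to rt, argon; then ice/H2O; EtOAc extraction and reversed-phase chromatography under inert gas
Reagents that add atoms: none
Why: Lewis acid dealkylation of aryl alkyl ethers by bromide attack at the alkyl carbon should cleave all six methyl and both ethyl ethers while leaving the three diaryl ether bonds, which have no alkyl carbon to attack.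

**Compound list**
1 | 2,4,6-trimethoxybenzaldehyde | COc1cc(OC)c(C=O)c(OC)c1 | starting material
2 | 2,4,6-trimethoxyphenyl formate | COc1cc(OC)c(OC=O)c(OC)c1 | intermediate
3 | 2,4,6-trimethoxyphenol | COc1cc(OC)c(O)c(OC)c1 | intermediate
4 | trichloroethylene | ClC=C(Cl)Cl | starting material
5 | dichloroacetylene (not isolated) | ClC#CCl | intermediate
6 | 2-{[(E)-1,2-dichloroethenyl]oxy}-1,3,5-trimethoxybenzene | Cl/C=C(/Cl)Oc1c(OC)cc(OC)cc1OC | intermediate
7 | 2-[(chloroethynyl)oxy]-1,3,5-trimethoxybenzene (not isolated) | ClC#COc1c(OC)cc(OC)cc1OC | intermediate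
8 | lithium [(2,4,6-trimethoxyphenoxy)ethynide] (not isolated) | [Li]C#COc1c(OC)cc(OC)cc1OC | intermediate
9 | 2-(ethynyloxy)-1,3,5-trimethoxybenzene | C#COc1c(OC)cc(OC)cc1OC | intermediate
10 | benzyloxyacetyl chloride | O=C(Cl)COCc1ccccc1 | starting material
11 | ethoxyacetylene | C#COCC | starting material
12 | benzyloxyketene (not isolated) | O=C=COCc1ccccc1 | intermediate
13 | rac-4-(benzyloxy)-3-ethoxycyclobut-2-en-1-one | CCOC1=CC(=O)C1OCc1ccccc1 | intermediate
14 | (Z)-4-(benzyloxy)-3-ethoxybuta-1,3-dien-1-one, benzyloxy trans to the ketene carbon (not isolated) | O=C=C/C(OCC)=C/OCc1ccccc1 | intermediate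
15 | rac-4-[(Z)-2-(benzyloxy)-1-ethoxyethenyl]-3-(2,4,6-trimethoxyphenoxy)cyclobut-2-en-1-one (not isolated) | O=C1C=C(Oc2c(OC)cc(OC)cc2OC)C1/C(OCC)=C/OCc1ccccc1 | intermediate
16 | (3E,5Z)-6-(benzyloxy)-5-ethoxy-3-(2,4,6-trimethoxyphenoxy)hexa-1,3,5-trien-1-one (not isolated) | O=C=C/C(Oc1c(OC)cc(OC)cc1OC)=C\C(OCC)=C\OCc1ccccc1 | intermediate
17 | rac-6-(benzyloxy)-5-ethoxy-3-(2,4,6-trimethoxyphenoxy)cyclohexa-2,4-dien-1-one (not isolated) | O=C1C=C(Oc2c(OC)cc(OC)cc2OC)C=C(OCC)C1OCc1ccccc1 | intermediate
18 | 2-(benzyloxy)-3-ethoxy-5-(2,4,6-trimethoxyphenoxy)phenol | CCOc1cc(Oc2c(OC)cc(OC)cc2OC)cc(O)c1OCc1ccccc1 | intermediate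
19 | 2-(benzyloxy)-1-ethoxy-3-methoxy-5-(2,4,6-trimethoxyphenoxy)benzene | CCOc1cc(Oc2c(OC)cc(OC)cc2OC)cc(OC)c1OCc1ccccc1 | intermediate
20 | 2-ethoxy-6-methoxy-4-(2,4,6-trimethoxyphenoxy)phenol | CCOc1cc(Oc2c(OC)cc(OC)cc2OC)cc(OC)c1O | intermediate
21 | 2-{[(E)-1,2-dichloroethenyl]oxy}-1-ethoxy-3-methoxy-5-(2,4,6-trimethoxyphenoxy)benzene | Cl/C=C(/Cl)Oc1c(OCC)cc(Oc2c(OC)cc(OC)cc2OC)cc1OC | intermediate
22 | 2-[(chloroethynyl)oxy]-1-ethoxy-3-methoxy-5-(2,4,6-trimethoxyphenoxy)benzene (not isolated) | ClC#COc1c(OCC)cc(Oc2c(OC)cc(OC)cc2OC)cc1OC | intermediate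
23 | lithium {[2-ethoxy-6-methoxy-4-(2,4,6-trimethoxyphenoxy)phenoxy]ethynide} (not isolated) | [Li]C#COc1c(OCC)cc(Oc2c(OC)cc(OC)cc2OC)cc1OC | intermediate
24 | 1-ethoxy-2-(ethynyloxy)-3-methoxy-5-(2,4,6-trimethoxyphenoxy)benzene | C#COc1c(OCC)cc(Oc2c(OC)cc(OC)cc2OC)cc1OC | intermediate
25 | 3,5-dimethoxyphenol | COc1cc(O)cc(OC)c1 | starting material
26 | ethyl bromoacetate | CCOC(=O)CBr | starting material
27 | ethyl (3,5-dimethoxyphenoxy)acetate | CCOC(=O)COc1cc(OC)cc(OC)c1 | intermediate
28 | (3,5-dimethoxyphenoxy)acetic acid | OC(=O)COc1cc(OC)cc(OC)c1 | intermediate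
29 | (3,5-dimethoxyphenoxy)acetyl chloride | COc1cc(OCC(=O)Cl)cc(OC)c1 | intermediate
30 | (3,5-dimethoxyphenoxy)ketene (not isolated) | O=C=COc1cc(OC)cc(OC)c1 | intermediate
31 | rac-4-(3,5-dimethoxyphenoxy)-3-ethoxycyclobut-2-en-1-one | CCOC1=CC(=O)C1Oc1cc(OC)cc(OC)c1 | intermediate
32 | (Z)-4-(3,5-dimethoxyphenoxy)-3-ethoxybuta-1,3-dien-1-one, aryloxy trans to the ketene carbon (not isolated) | O=C=C/C(OCC)=C/Oc1cc(OC)cc(OC)c1 | intermediate
33 | rac-4-[(Z)-2-(3,5-dimethoxyphenoxy)-1-ethoxyethenyl]-3-[2-ethoxy-6-methoxy-4-(2,4,6-trimethoxyphenoxy)phenoxy]cyclobut-2-en-1-one (not isolated) | O=C1C=C(Oc2c(OCC)cc(Oc3c(OC)cc(OC)cc3OC)cc2OC)C1/C(OCC)=C/Oc1cc(OC)cc(OC)c1 | intermediate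
34 | (3E,5Z)-6-(3,5-dimethoxyphenoxy)-5-ethoxy-3-[2-ethoxy-6-methoxy-4-(2,4,6-trimethoxyphenoxy)phenoxy]hexa-1,3,5-trien-1-one (not isolated) | O=C=C/C(Oc1c(OCC)cc(Oc2c(OC)cc(OC)cc2OC)cc1OC)=C\C(OCC)=C\Oc1cc(OC)cc(OC)c1 | intermediate
35 | rac-6-(3,5-dimethoxyphenoxy)-5-ethoxy-3-[2-ethoxy-6-methoxy-4-(2,4,6-trimethoxyphenoxy)phenoxy]cyclohexa-2,4-dien-1-one (not isolated) | O=C1C=C(Oc2c(OCC)cc(Oc3c(OC)cc(OC)cc3OC)cc2OC)C=C(OCC)C1Oc1cc(OC)cc(OC)c1 | intermediate
36 | 2-(3,5-dimethoxyphenoxy)-3-ethoxy-5-[2-ethoxy-6-methoxy-4-(2,4,6-trimethoxyphenoxy)phenoxy]phenol | COc1cc(OC)cc(Oc2c(O)cc(Oc3c(OCC)cc(Oc4c(OC)cc(OC)cc4OC)cc3OC)cc2OCC)c1 | intermediate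
37 | tetraphlorethol C | Oc1cc(O)cc(Oc2c(O)cc(Oc3c(O)cc(Oc4c(O)cc(O)cc4O)cc3O)cc2O)c1 | target

**Step count**
Total steps: 16.
Longest linear sequence: 11 steps (1, 2, 3, 4, 6, 7, 8, 9, 10, 15, 16).

**Steps most likely to fail**

1. Step 6 (new method). The 3-ethoxy group stabilises cyclobutenone 13, so ring opening may need a temperature at which the terminal ynol ether 9 oligomerises. The vinylketene may also be lost to dimerisation or to acylation of the product phenol before it meets the alkyne.
Fallback (known chemistry), setting out from phenol 3 and coming back at 19: ring C would be brought in as a ready-made aryl bromide and joined to the ring D oxygen by copper-catalysed Ullmann etherification. The hindered partner is the phenol, and the halide sits on a carbon flanked by two hydrogens. Bought 5-bromo-2-hydroxy-3-methoxybenzaldehyde would be benzylated (BnBr, K2CO3, DMF) to 2-(benzyloxy)-5-bromo-3-methoxybenzaldehyde F1. Baeyer–Villiger oxidation (mCPBA, CH2Cl2) should give 2-(benzyloxy)-5-bromo-3-methoxyphenyl formate F2, methanolysis (K2CO3, MeOH) 2-(benzyloxy)-5-bromo-3-methoxyphenol F3, and ethylation (EtI, K2CO3, DMF) 2-(benzyloxy)-5-bromo-1-ethoxy-3-methoxybenzene F4. Coupling of F4 with 3 (CuI, picolinic acid, K3PO4, DMSO, 90 to 110 °C, argon) should give 19, after which steps 8 to 16 follow unchanged.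

2. Step 15 (new method, key step). The aryloxy cyclobutenone 31 may decompose or reclose unproductively, and the larger, more hindered ynol ether 24 may be captured too slowly, so that ketene dimerisation and alkyne oligomerisation take over.
Fallback (known chemistry), setting out from phenol 20 and coming back at 37: rings B and A would be attached one after the other by the same Ullmann etherification. Phenol 20 would be coupled with 2-(benzyloxy)-5-bromo-1-ethoxy-3-methoxybenzene F4, prepared from bought 5-bromo-2-hydroxy-3-methoxybenzaldehyde through F1, F2 and F3 as described under step 6 (CuI, picolinic acid, K3PO4, DMSO, 90 to 110 °C), to give the benzyl-protected trimer 2-(benzyloxy)-1-ethoxy-5-[2-ethoxy-6-methoxy-4-(2,4,6-trimethoxyphenoxy)phenoxy]-3-methoxybenzene F5. Hydrogenolysis (H2, Pd/C) should give the hindered trimer phenol 2-ethoxy-4-[2-ethoxy-6-methoxy-4-(2,4,6-trimethoxyphenoxy)phenoxy]-6-methoxyphenol F6. A second coupling of the same kind with bought 1-iodo-3,5-dimethoxybenzene should give the fully alkylated tetramer 2-(3,5-dimethoxyphenoxy)-1-ethoxy-5-[2-ethoxy-6-methoxy-4-(2,4,6-trimethoxyphenoxy)phenoxy]-3-methoxybenzene F7. BBr3 under the conditions of step 16 (seven methyl and two ethyl ethers) would convert F7 into 37.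

3. Step 14. Intramolecular acylation of the very electron-rich ring A by the acid chloride or the ketene, together with ketene dimerisation, may outrun the intermolecular cycloaddition with ethoxyacetylene.
Fallback, setting out from cyclobutenone 13 and ynol ether 24 and coming back at 37: ring B would be grown with the benzyloxy cyclobutenone that has no nucleophilic arene, and ring A added afterwards. Benzannulation of 24 with 13 under the conditions of step 6 should give 2-(benzyloxy)-3-ethoxy-5-[2-ethoxy-6-methoxy-4-(2,4,6-trimethoxyphenoxy)phenoxy]phenol F8. O-Methylation (MeI, K2CO3, DMF) would give the benzyl-protected trimer F5, hydrogenolysis the trimer phenol F6, and Ullmann coupling with 1-iodo-3,5-dimethoxybenzene (CuI, picolinic acid, K3PO4, DMSO) the fully alkylated tetramer F7, which BBr3 converts into 37.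

**Further compounds**
F1 | step 6 | 2-(benzyloxy)-5-bromo-3-methoxybenzaldehyde | COc1cc(Br)cc(C=O)c1OCc1ccccc1
F2 | step 6 | 2-(benzyloxy)-5-bromo-3-methoxyphenyl formate | COc1cc(Br)cc(OC=O)c1OCc1ccccc1
F3 | step 6 | 2-(benzyloxy)-5-bromo-3-methoxyphenol | COc1cc(Br)cc(O)c1OCc1ccccc1
F4 | step 6 | 2-(benzyloxy)-5-bromo-1-ethoxy-3-methoxybenzene | CCOc1cc(Br)cc(OC)c1OCc1ccccc1
F5 | step 15 | 2-(benzyloxy)-1-ethoxy-5-[2-ethoxy-6-methoxy-4-(2,4,6-trimethoxyphenoxy)phenoxy]-3-methoxybenzene | CCOc1cc(Oc2c(OCC)cc(Oc3c(OC)cc(OC)cc3OC)cc2OC)cc(OC)c1OCc1ccccc1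
F6 | step 15 | 2-ethoxy-4-[2-ethoxy-6-methoxy-4-(2,4,6-trimethoxyphenoxy)phenoxy]-6-methoxyphenol | CCOc1cc(Oc2c(OCC)cc(Oc3c(OC)cc(OC)cc3OC)cc2OC)cc(OC)c1O
F7 | step 15 | 2-(3,5-dimethoxyphenoxy)-1-ethoxy-5-[2-ethoxy-6-methoxy-4-(2,4,6-trimethoxyphenoxy)phenoxy]-3-methoxybenzene | COc1cc(OC)cc(Oc2c(OC)cc(Oc3c(OCC)cc(Oc4c(OC)cc(OC)cc4OC)cc3OC)cc2OCC)c1
F8 | step 14 | 2-(benzyloxy)-3-ethoxy-5-[2-ethoxy-6-methoxy-4-(2,4,6-trimethoxyphenoxy)phenoxy]phenol | CCOc1cc(Oc2c(OCC)cc(Oc3c(OC)cc(OC)cc3OC)cc2OC)cc(O)c1OCc1ccccc1
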